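**Retrosynthetic overview**
1. Last disconnection: five benzyl carbonates on the two phloroglucinol-type rings, removed by neutral hydrogenolysis. No acid or base touches Cα–H once it is set.
2. Key disconnection: Cα–CH(C6H4OH)2. A chiral phosphoric acid catalyses a dehydrative 1,6-addition of the enol of a 3-phenacylchromone to the p-quinone methide formed in the flask from bis(4-hydroxyphenyl)methanol. This joins a C17 and a C13 half, completes the C30 skeleton and sets the only stereocentre. A quinone methide at this carbon is borrowed from the presumed biogenesis (aryl migration in a 3,3''-biflavanone).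
3. Enabling feature: each of the two phenyl rings on the CHAr2 carbon carries a para-OH, so either ring can become the cyclohexadienone ring of a p-quinone methide with the exocyclic carbon as electrophile. The rings are identical, so that carbon is not stereogenic. The Cα methylene lies between the aroyl C=O and C3 of the γ-pyrone ring, so it enolises readily and with one geometry.
4. Nucleophile: the chain aroyl C=O–Cα–C3–C4(=O) is a hidden succinyl unit. It unfolds to two Friedel–Crafts acylations of phloroglucinol by a succinic half-ester chloride, with a C1 (DMF) insertion between them.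
5. Ring order: all four benzene rings are bought. The γ-pyrone ring is the only ring made (step 2), before the key step, which closes no ring.

Key step: step 7

Assumption: the sense of induction of the phosphoric acid cannot be derived from a close precedent. The (R)-catalyst is written, and its enantiomer is used if the first run should give the (S)-product.

Step 1
Reactants: 1 phloroglucinol (benzene-1,3,5-triol); 2 methyl 4-chloro-4-oxobutanoate
Product: 3 methyl 4-oxo-4-(2,4,6-trihydroxyphenyl)butanoate
Conditions: AlCl3 (4 equiv), CH2Cl2–PhNO2, 0 → 40 °C; ice/aq HCl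
Reagents that add atoms: none
Why: Friedel–Crafts acylation: the acid chloride end of 2 is far more electrophilic than its ester end, and the first aluminium-chelated aryl ketone deactivates the ring, so one acyl group should enter and the ester should stay.

Step 2
Reactants: 3 methyl 4-oxo-4-(2,4,6-trihydroxyphenyl)butanoate
Product: 5 methyl 2-(5,7-dihydroxy-4-oxo-4H-chromen-3-yl)acetate, via enaminone methyl 3-[(dimethylamino)methylidene]-4-oxo-4-(2,4,6-trihydroxyphenyl)butanoate 4 (not isolated)
Conditions: BF3·OEt2 (6 equiv), DMF, 10 °C; MsCl (3 equiv) in DMF, 55 → 80 °C; H2O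
Reagents that add atoms: N,N-dimethylformamide, CN(C)C=O
Why: Vilsmeier-type C1 insertion/cyclisation known for polyhydroxy-deoxybenzoins and dihydrochalcones (isoflavone and 3-benzylchromone synthesis): the boron chelate of the o-hydroxyaryl ketone enolises toward its own CH2 and not the ester CH2, the iminium reagent gives enaminone 4, and an ortho OH closes the γ-pyrone ring by addition–elimination with loss of dimethylamine, whereas a free acid in place of the ester would divert to a butenolide, which is why the ester is carried.

Step 3
Reactants: 5 methyl 2-(5,7-dihydroxy-4-oxo-4H-chromen-3-yl)acetate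
Product: 6 2-(5,7-dihydroxy-4-oxo-4H-chromen-3-yl)acetic acid
Conditions: 6 M HCl–AcOH (1:1), 90 °C
Reagents that add atoms: water, O
Why: Acid-catalysed ester hydrolysis (AAC2), chosen because the γ-pyrone ring is inert to hot aqueous acid whereas hydroxide would attack its C2 and open it.

Step 4
Reactants: 6 2-(5,7-dihydroxy-4-oxo-4H-chromen-3-yl)acetic acid; 1 phloroglucinol (2 equiv)
Product: 7 5,7-dihydroxy-3-[2-oxo-2-(2,4,6-trihydroxyphenyl)ethyl]-4H-chromen-4-one
Conditions: BF3·OEt2 (neat), 75 °C, Ar; H2O
Reagents that add atoms: none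
Why: Friedel–Crafts (Nencki-type) acylation of phloroglucinol by a free arylacetic-type acid in BF3·OEt2, the standard entry to 2,4,6-trihydroxydeoxybenzoins, in which the excess of 1 should outrun the much less nucleophilic, carbonyl-deactivated A ring of 6.

Step 5
Reactants: 7 5,7-dihydroxy-3-[2-oxo-2-(2,4,6-trihydroxyphenyl)ethyl]-4H-chromen-4-one
Product: 8 pentakis(benzyl carbonate) of 7, i.e. dibenzyl 3-(2-oxo-2-{2,4,6-tris[(benzyloxycarbonyl)oxy]phenyl}ethyl)-4-oxo-4H-chromene-5,7-diyl biscarbonate
Conditions: CbzCl (6 equiv), pyridine, DMAP (cat.), CH2Cl2, 0 °C → rt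
Reagents that add atoms: benzyl chloroformate, O=C(Cl)OCc1ccccc1
Why: O-Acylation of phenols via the acylpyridinium salt, with pyridine too weak a base to deprotonate the CH2; the five carbonates turn donor OH groups into acceptors, which shuts off ring C-alkylation in step 7, raises the enol content of the ketone and allows removal without acid or base.

Step 6
Reactants: 9 4,4'-dihydroxybenzophenone
Product: 10 bis(4-hydroxyphenyl)methanol
Conditions: NaBH4 (3 equiv), EtOH, 0 → 50 °C; pH 7 buffer, used without storage
Reagents that add atoms: none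
Why: Borohydride reduction of a diaryl ketone, with the work-up kept at pH 7 because traces of acid already ionise 10.

Step 7
Reactants: 8 pentakis(benzyl carbonate) of 7 (1.5 equiv); 10 bis(4-hydroxyphenyl)methanol
Product: 13 (R)-pentacarbonate, i.e. 8 carrying a bis(4-hydroxyphenyl)methyl group at Cα with (R) configuration at Cα, via p-quinone methide 4-[(4-hydroxyphenyl)methylidene]cyclohexa-2,5-dien-1-one 11 (not isolated), via the (Z)-enol tautomer of the pentacarbonate 12 (not isolated)
Conditions: (R)-TRIP [(R)-3,3'-bis(2,4,6-triisopropylphenyl)-1,1'-binaphthyl-2,2'-diyl hydrogen phosphate] (10 mol %), 4 Å MS, DCE, 0 °C; 10 in EtOAc added by syringe pump over 8 h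
Reagents that add atoms: none
Why: Proposed new method: the phosphoric acid dehydrates 10 to the hydrogen-bonded/ion-paired p-quinone methide 11 and at the same time catalyses enolisation of 8 to the (Z)-enol 12, whose α-carbon adds to the exocyclic carbon of 11 in a 1,6-conjugate addition that rearomatises the dienone ring and forms the Cα–CHAr2 bond. The closest known reaction types are chiral-phosphoric-acid-catalysed 1,6-additions to p-quinone methides generated in situ from p-hydroxybenzhydrols, phosphoric-acid "enol catalysis" of ketones and the organocatalytic SN1-type α-benzhydrylation of aldehydes, but the enol of an acyclic α-heteroaryl aryl ketone has not served as the carbon nucleophile. No ring is closed. The one new stereocentre (Cα, R) is controlled by the catalyst: the phosphate bridges the enol O–H and the quinone methide oxygen, A(1,3) strain holds the 2,6-disubstituted aryl group cis to H so that only the (Z)-enol is present, the 3,3'-aryl walls leave one enol face open, and the quinone methide geometry does not matter because the benzhydryl carbon bears two identical rings. The step needs Cα-alkylation rather than ring C-alkylation and only one alkylation, which is secured by the five electron-withdrawing carbonates (both oxygenated rings of 8 become poor Friedel–Crafts partners), by slow addition of 10 to excess 8 (O-alkylation of phenols is reversible under the acid) and by the bulk of the product. The product should keep its configuration because its enol would be tetrasubstituted and severely strained and should therefore form far more slowly than 12.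

Step 8
Reactants: 13 (R)-pentacarbonate
Product: 14 target, 3-[(2R)-1,1-bis(4-hydroxyphenyl)-3-oxo-3-(2,4,6-trihydroxyphenyl)propan-2-yl]-5,7-dihydroxy-4H-chromen-4-one
Conditions: H2 (1 atm), 5 % Pd/C, EtOAc–THF, rt, stopped after uptake of 5 equiv
Reagents that add atoms: none
Why: Hydrogenolysis of the benzyl–O bonds followed by spontaneous decarboxylation of the aryl hydrogen carbonates, in a neutral medium so that Cα–H is not enolised, and the hindered trisubstituted C2=C3 bond of the pyrone ring and the electron-rich aryl ketone should not be reduced at 1 atm.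

**Compound list**
1 | phloroglucinol | Oc1cc(O)cc(O)c1 | starting material
2 | methyl 4-chloro-4-oxobutanoate | COC(=O)CCC(=O)Cl | starting material
3 | methyl 4-oxo-4-(2,4,6-trihydroxyphenyl)butanoate | COC(=O)CCC(=O)c1c(O)cc(O)cc1O | intermediate
4 | methyl 3-[(dimethylamino)methylidene]-4-oxo-4-(2,4,6-trihydroxyphenyl)butanoate (alkene geometry of no consequence) | COC(=O)CC(=CN(C)C)C(=O)c1c(O)cc(O)cc1O | intermediate (not isolated)
5 | methyl 2-(5,7-dihydroxy-4-oxo-4H-chromen-3-yl)acetate | COC(=O)Cc1coc2cc(O)cc(O)c2c1=O | intermediate
6 | 2-(5,7-dihydroxy-4-oxo-4H-chromen-3-yl)acetic acid | OC(=O)Cc1coc2cc(O)cc(O)c2c1=O | intermediate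
7 | 5,7-dihydroxy-3-[2-oxo-2-(2,4,6-trihydroxyphenyl)ethyl]-4H-chromen-4-one | O=C(Cc1coc2cc(O)cc(O)c2c1=O)c1c(O)cc(O)cc1O | intermediate
8 | pentakis(benzyl carbonate) of 7 | O=C(Cc1coc2cc(OC(=O)OCc3ccccc3)cc(OC(=O)OCc3ccccc3)c2c1=O)c1c(OC(=O)OCc2ccccc2)cc(OC(=O)OCc2ccccc2)cc1OC(=O)OCc1ccccc1 | intermediate
9 | 4,4'-dihydroxybenzophenone | O=C(c1ccc(O)cc1)c1ccc(O)cc1 | starting material
10 | bis(4-hydroxyphenyl)methanol | OC(c1ccc(O)cc1)c1ccc(O)cc1 | intermediate
11 | 4-[(4-hydroxyphenyl)methylidene]cyclohexa-2,5-dien-1-one (p-quinone methide) | O=C1C=CC(=Cc2ccc(O)cc2)C=C1 | intermediate (not isolated)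
12 | (Z)-enol of 8 (enol OH cis to the chromon-3-yl group, aryl cis to H) | O/C(c1c(OC(=O)OCc2ccccc2)cc(OC(=O)OCc2ccccc2)cc1OC(=O)OCc1ccccc1)=C\c1coc2cc(OC(=O)OCc3ccccc3)cc(OC(=O)OCc3ccccc3)c2c1=O | intermediate (not isolated)
13 | (R)-pentacarbonate, Cα-[bis(4-hydroxyphenyl)methyl] derivative of 8 | O=C(c1c(OC(=O)OCc2ccccc2)cc(OC(=O)OCc2ccccc2)cc1OC(=O)OCc1ccccc1)[C@@H](c1coc2cc(OC(=O)OCc3ccccc3)cc(OC(=O)OCc3ccccc3)c2c1=O)C(c1ccc(O)cc1)c1ccc(O)cc1 | intermediate
14 | 3-[(2R)-1,1-bis(4-hydroxyphenyl)-3-oxo-3-(2,4,6-trihydroxyphenyl)propan-2-yl]-5,7-dihydroxy-4H-chromen-4-one | O=C(c1c(O)cc(O)cc1O)[C@@H](c1coc2cc(O)cc(O)c2c1=O)C(c1ccc(O)cc1)c1ccc(O)cc1 | target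

Total step count: 8. Longest linear sequence: 7 (steps 1–5, 7, 8).

**Steps most likely to fail**

**1. Step 7.**
- Risk: enolisation of 8 may be slower than Friedel–Crafts self-condensation of the quinone methide with the phenol rings.
- Risk: the catalyst may discriminate the enol faces poorly.
- Risk: the enol oxygen may attack C2 of the pyrone ring in a Paal–Knorr-type recyclisation.
- Fallback (known chemistry): it sets out from 8 and 10. The two fragments are joined without asymmetric induction by an achiral acid (diphenyl phosphate or Bi(OTf)3, DCE, rt). This is the established acid-catalysed dehydrative alkylation of enolisable carbonyl compounds with electron-rich benzhydrols, and it should give the racemic pentacarbonate F1. Preparative SFC on an immobilised polysaccharide chiral phase then separates the (R)-enantiomer from the (S)-pentacarbonate F2. The route is rejoined at 13.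

**2. Step 4.**
- Risk: at 75 °C in BF3·OEt2 the new 1,4-dicarbonyl array (aryl ketone C=O and the masked formyl carbon C2 of the pyrone ring) may recyclise to a 2-aryl-4-aroylfuran.
- Risk: the A ring of 6 may be acylated in competition.
- Fallback: it sets out from 1 and replaces the acid-based acylation by a nitrile-based one run at 0 °C.
  - Friedel–Crafts acylation of 1 with commercial 3-cyanopropanoyl chloride (AlCl3, CH2Cl2–PhNO2) should give 4-oxo-4-(2,4,6-trihydroxyphenyl)butanenitrile F3.
  - The C1 insertion of step 2 should give (5,7-dihydroxy-4-oxo-4H-chromen-3-yl)acetonitrile F4.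
  - Houben–Hoesch reaction of F4 with 1 (dry HCl, ZnCl2, Et2O–dioxane, 0 °C) should precipitate the ketiminium chloride F5.
  - F5 is hydrolysed in water at 90 °C. The route is rejoined at 7.

**3. Step 5.**
- Risk: acylation of the three chelated hydroxyls may stay incomplete.
- Risk: the enol oxygen may be acylated.
- Risk: a carbonate may migrate from O to the activated CH2 (Baker–Venkataraman-type transfer).
- Fallback: it sets out from 7 and exchanges electronic for steric shielding, and hydrogenolysis for fluoride.
  - TBSCl, imidazole, DMF should give the pentakis(tert-butyldimethylsilyl) ether F6, whose ring C–H positions are each flanked by two bulky silyloxy groups.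
  - Coupling with 10 under the conditions of step 7 should give the (R)-configured pentasilyl coupling product F7.
  - Et3N·3HF in THF at 0 °C removes the silyl groups. The route is rejoined at 14.

**Further compounds**
F1 | step 7 | racemic pentacarbonate (rac-13) | O=C(c1c(OC(=O)OCc2ccccc2)cc(OC(=O)OCc2ccccc2)cc1OC(=O)OCc1ccccc1)C(c1coc2cc(OC(=O)OCc3ccccc3)cc(OC(=O)OCc3ccccc3)c2c1=O)C(c1ccc(O)cc1)c1ccc(O)cc1
F2 | step 7 | (S)-pentacarbonate (ent-13) | O=C(c1c(OC(=O)OCc2ccccc2)cc(OC(=O)OCc2ccccc2)cc1OC(=O)OCc1ccccc1)[C@H](c1coc2cc(OC(=O)OCc3ccccc3)cc(OC(=O)OCc3ccccc3)c2c1=O)C(c1ccc(O)cc1)c1ccc(O)cc1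
F3 | step 4 | 4-oxo-4-(2,4,6-trihydroxyphenyl)butanenitrile | N#CCCC(=O)c1c(O)cc(O)cc1O
F4 | step 4 | (5,7-dihydroxy-4-oxo-4H-chromen-3-yl)acetonitrile | N#CCc1coc2cc(O)cc(O)c2c1=O
F5 | step 4 | ketiminium chloride of 7 | [Cl-].[NH2+]=C(Cc1coc2cc(O)cc(O)c2c1=O)c1c(O)cc(O)cc1O
F6 | step 5 | pentakis(tert-butyldimethylsilyl) ether of 7 | O=C(Cc1coc2cc(O[Si](C)(C)C(C)(C)C)cc(O[Si](C)(C)C(C)(C)C)c2c1=O)c1c(O[Si](C)(C)C(C)(C)C)cc(O[Si](C)(C)C(C)(C)C)cc1O[Si](C)(C)C(C)(C)C
F7 | step 5 | (R)-pentasilyl coupling product | O=C(c1c(O[Si](C)(C)C(C)(C)C)cc(O[Si](C)(C)C(C)(C)C)cc1O[Si](C)(C)C(C)(C)C)[C@@H](c1coc2cc(O[Si](C)(C)C(C)(C)C)cc(O[Si](C)(C)C(C)(C)C)c2c1=O)C(c1ccc(O)cc1)c1ccc(O)cc1
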